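**Retrosynthetic overview** (ring numbering: C1 = C=O, C2 = CH, C3 = C–OMe, C4 = ketal carbon, C5 = CH2, C6 = CH–allyl)
1. Last bond is C4–OMe: Ag(I)-mediated exchange of a C4 O,S-ketal, in which both C4 epimers pass through one ring aryl-oxocarbenium ion and methanol should enter trans to the C6 allyl group.
2. C6–allyl and the 6S centre: Pd-catalysed decarboxylative asymmetric allylation of the allyl enol carbonate of the C6-unsubstituted ketone.
3. The only ring made, the cyclohexenone, comes from a one-pot Michael–Dieckmann annulation of an acyclic O,S-acetal ester with allyl acrylate: C4–C5 first, then ring closure by the C1–C6 bond.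
4. Enabling feature: the vinylogous ester C1(=O)–C2=C3(OMe) with the heteroatom-bearing C4 next to it. In the open chain C4–H is γ to the C1 ester and flanked by S and O (acidic, soft donor), and the E C2=C3 bond holds C1 cis to C4, so the C6 ester enolate reaches C1 through a six-membered transition state.
5. The aryl ether comes from 2-allyl-4,5-dimethoxyphenol (O-allylation and Claisen rearrangement of 3,4-dimethoxyphenol), attached by substitution of an α-chloro sulfide.

Key step: step 5

Remark: the sense of induction of the Trost ligand in step 8 is assigned by analogy with cyclohexanone-type enol carbonates and has to be confirmed on the first sample; the antipodal ligand is the remedy if it is reversed.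

Step 1
Reactants: 1 3,4-dimethoxyphenol; 2 allyl bromide
Product: 3 4-(allyloxy)-1,2-dimethoxybenzene
Conditions: K2CO3, acetone, reflux
Reagents that add atoms: allyl bromide (2), C=CCBr
Why: Williamson ether synthesis, the phenoxide displaces bromide from the allylic halide.

Step 2
Reactants: 3 4-(allyloxy)-1,2-dimethoxybenzene
Product: 4 2-allyl-4,5-dimethoxyphenol
Conditions: N,N-diethylaniline, 195 °C
Reagents that add atoms: none
Why: aromatic Claisen rearrangement ([3,3]) followed by tautomerisation, expected to go mainly to the ortho position that is not flanked by the 3-methoxy group.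

Step 3
Reactants: 5 methyl (E)-4-bromo-3-methoxybut-2-enoate; 6 thiophenol
Product: 7 methyl (E)-3-methoxy-4-(phenylthio)but-2-enoate
Conditions: K2CO3, acetone, 0 °C to rt
Reagents that add atoms: thiophenol (6), Sc1ccccc1
Why: SN2 displacement of the primary bromide by thiophenolate, which leaves the E enol ether untouched.

Step 4
Reactants: 7 methyl (E)-3-methoxy-4-(phenylthio)but-2-enoate; 4 2-allyl-4,5-dimethoxyphenol
Product: 9 methyl (E)-4-(2-allyl-4,5-dimethoxyphenoxy)-3-methoxy-4-(phenylthio)but-2-enoate (racemic), via α-chloro sulfide 8 (not isolated)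
Conditions: NCS, toluene, 0 °C to rt, filter off succinimide; then 4, KOt-Bu, THF, 0 °C to rt
Reagents that add atoms: 2-allyl-4,5-dimethoxyphenol (4), C=CCc1cc(OC)c(OC)cc1O
Why: α-chlorination of the sulfide by NCS (chlorosulfonium/thionium, Pummerer-type) followed by substitution of the α-chloro sulfide by the potassium phenoxide gives the O,S-acetal, and chlorination precedes introduction of the electron-rich arene so that the ring is not chlorinated.

Step 5
Reactants: 9 methyl (E)-4-(2-allyl-4,5-dimethoxyphenoxy)-3-methoxy-4-(phenylthio)but-2-enoate; 10 allyl acrylate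
Product: 12 allyl 5-(2-allyl-4,5-dimethoxyphenoxy)-4-methoxy-2-oxo-5-(phenylthio)cyclohex-3-ene-1-carboxylate (mixture of stereoisomers), via Michael adduct lithium enolate 11 (not isolated)
Conditions: LiHMDS (1.1 equiv), THF, −78 °C; allyl acrylate, −78 to 0 °C; aq NH4Cl
Reagents that add atoms: allyl acrylate (10), C=CC(=O)OCC=C
Why: LiHMDS removes the C4–H of 9 (γ to the ester through the C2=C3 enol ether and flanked by S and O), the sulfur-stabilised terminus of the dienolate adds to allyl acrylate (C4–C5 bond) to give ester enolate 11, and this enolate attacks the C1 methyl ester in a Dieckmann condensation that closes the cyclohexenone ring by the C1–C6 bond with loss of methoxide. The closest known reaction types are the Staunton–Weinreb annulation and tandem Michael–Dieckmann annulations of acrylates. The six-membered ring closes in a 6-exo-trig acyl substitution, the enolate carbon C6 adding to the ester carbonyl C1. The two new stereocentres need no control here: C6 (α-carbon of a β-keto ester) is enolised under the conditions and set in step 8, and C4 (O,S-ketal) is erased through the oxocarbenium ion of step 9. The step needs γ- over α-attack of the dienolate and retention of the E geometry that keeps C1 cis to C4; the first should be secured by the α-thio stabilisation of the γ-terminus and by the fact that only the γ-adduct can cyclise irreversibly to the deprotonated β-keto ester while α-adducts can revert, the second by running the addition at −78 °C on the E ester.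

Step 6
Reactants: 12 allyl 5-(2-allyl-4,5-dimethoxyphenoxy)-4-methoxy-2-oxo-5-(phenylthio)cyclohex-3-ene-1-carboxylate
Product: 13 4-(2-allyl-4,5-dimethoxyphenoxy)-3-methoxy-4-(phenylthio)cyclohex-2-en-1-one (racemic)
Conditions: Pd(OAc)2 (cat.), PPh3, HCO2H, Et3N, THF, rt
Reagents that add atoms: none
Why: Tsuji-type Pd-catalysed deallylation (formate reduction of the π-allyl complex) and decarboxylation of the resulting β-keto acid under buffered conditions that spare the O,S-ketal and the vinylogous ester.

Step 7
Reactants: 13 4-(2-allyl-4,5-dimethoxyphenoxy)-3-methoxy-4-(phenylthio)cyclohex-2-en-1-one; 14 allyl chloroformate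
Product: 15 allyl 4-(2-allyl-4,5-dimethoxyphenoxy)-5-methoxy-4-(phenylthio)cyclohexa-1,5-dien-1-yl carbonate (racemic)
Conditions: NaHMDS, TMEDA, THF, −78 °C; allyl chloroformate
Reagents that add atoms: allyl chloroformate (14), C=CCOC(Cl)=O
Why: O-acylation of the sodium enolate (enol carbonate formation), regiodefined because C6 is the only enolisable position.

Step 8
Reactants: 15 allyl 4-(2-allyl-4,5-dimethoxyphenoxy)-5-methoxy-4-(phenylthio)cyclohexa-1,5-dien-1-yl carbonate
Product: 16 (6S)-6-allyl-4-(2-allyl-4,5-dimethoxyphenoxy)-3-methoxy-4-(phenylthio)cyclohex-2-en-1-one (both C4 epimers)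
Conditions: Pd2(dba)3·CHCl3 (cat.), (R,R)-ANDEN-phenyl Trost ligand (cat.), 1,4-dioxane, rt
Reagents that add atoms: none
Why: decarboxylative asymmetric allylic alkylation, in which Pd(0) ionises the enol carbonate, loss of CO2 gives a π-allyl-Pd/enolate ion pair in the chiral pocket and the ligand directs the allyl group to one face of C6, while the neutral conditions should keep the new tertiary α-centre from racemising and both C4 epimers are carried on because C4 is erased in step 9.

Step 9
Reactants: 16 (6S)-6-allyl-4-(2-allyl-4,5-dimethoxyphenoxy)-3-methoxy-4-(phenylthio)cyclohex-2-en-1-one; 17 methanol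
Product: 19 (4R,6S)-6-allyl-4-(2-allyl-4,5-dimethoxyphenoxy)-3,4-dimethoxycyclohex-2-en-1-one, via ring aryl-oxocarbenium triflate 18 (not isolated)
Conditions: AgOTf, 2,6-lutidine, 4 Å MS, MeOH–CH2Cl2, −40 °C
Reagents that add atoms: methanol (17), CO
Why: thiophilic Ag(I) activation (O,S- to O,O-ketal exchange) expels silver thiolate from either C4 epimer to give the same oxocarbenium ion 18, which methanol should capture along the axial trajectory of the half-chair that keeps the C6 allyl group pseudo-equatorial, that is trans to the allyl group, leaving the aryloxy group cis to it (4R), while the buffered conditions should suppress proton loss from C5 and aromatisation.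

**Compound list**
1 | 3,4-dimethoxyphenol | COc1ccc(O)cc1OC | starting material
2 | allyl bromide | C=CCBr | starting material
3 | 4-(allyloxy)-1,2-dimethoxybenzene | C=CCOc1ccc(OC)c(OC)c1 | intermediate
4 | 2-allyl-4,5-dimethoxyphenol | C=CCc1cc(OC)c(OC)cc1O | intermediate
5 | methyl (E)-4-bromo-3-methoxybut-2-enoate | COC(=O)/C=C(/OC)CBr | starting material
6 | thiophenol | Sc1ccccc1 | starting material
7 | methyl (E)-3-methoxy-4-(phenylthio)but-2-enoate | COC(=O)/C=C(/OC)CSc1ccccc1 | intermediate
8 | methyl (E)-4-chloro-3-methoxy-4-(phenylthio)but-2-enoate (α-chloro sulfide, racemic, not isolated) | COC(=O)/C=C(/OC)C(Cl)Sc1ccccc1 | intermediate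
9 | methyl (E)-4-(2-allyl-4,5-dimethoxyphenoxy)-3-methoxy-4-(phenylthio)but-2-enoate (racemic) | COC(=O)/C=C(/OC)C(Oc1cc(OC)c(OC)cc1CC=C)Sc1ccccc1 | intermediate
10 | allyl acrylate | C=CC(=O)OCC=C | starting material
11 | Michael adduct lithium enolate (lithium enolate of the allyl ester of 1-allyl 7-methyl (E)-4-(2-allyl-4,5-dimethoxyphenoxy)-5-methoxy-4-(phenylthio)hept-5-enedioate, not isolated) | COC(=O)/C=C(/OC)C(Oc1cc(OC)c(OC)cc1CC=C)(Sc1ccccc1)CC=C([O-])OCC=C.[Li+] | intermediate
12 | allyl 5-(2-allyl-4,5-dimethoxyphenoxy)-4-methoxy-2-oxo-5-(phenylthio)cyclohex-3-ene-1-carboxylate (mixture of stereoisomers) | C=CCOC(=O)C1CC(Oc2cc(OC)c(OC)cc2CC=C)(Sc2ccccc2)C(OC)=CC1=O | intermediate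
13 | 4-(2-allyl-4,5-dimethoxyphenoxy)-3-methoxy-4-(phenylthio)cyclohex-2-en-1-one (racemic) | C=CCc1cc(OC)c(OC)cc1OC1(Sc2ccccc2)CCC(=O)C=C1OC | intermediate
14 | allyl chloroformate | C=CCOC(Cl)=O | starting material
15 | allyl 4-(2-allyl-4,5-dimethoxyphenoxy)-5-methoxy-4-(phenylthio)cyclohexa-1,5-dien-1-yl carbonate (racemic) | C=CCOC(=O)OC1=CCC(Oc2cc(OC)c(OC)cc2CC=C)(Sc2ccccc2)C(OC)=C1 | intermediate
16 | (6S)-6-allyl-4-(2-allyl-4,5-dimethoxyphenoxy)-3-methoxy-4-(phenylthio)cyclohex-2-en-1-one (both C4 epimers) | C=CCc1cc(OC)c(OC)cc1OC1(Sc2ccccc2)C[C@H](CC=C)C(=O)C=C1OC | intermediate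
17 | methanol | CO | starting material
18 | [(5S)-5-allyl-2-methoxy-4-oxocyclohex-2-en-1-ylidene](2-allyl-4,5-dimethoxyphenyl)oxonium triflate (not isolated) | C=CCc1cc(OC)c(OC)cc1[O+]=C1C[C@H](CC=C)C(=O)C=C1OC.[O-]S(=O)(=O)C(F)(F)F | intermediate
19 | (4R,6S)-6-allyl-4-(2-allyl-4,5-dimethoxyphenoxy)-3,4-dimethoxycyclohex-2-en-1-one | C=CCc1cc(OC)c(OC)cc1O[C@]1(OC)C[C@H](CC=C)C(=O)C=C1OC | target

**Step count:** 9 steps in total; longest linear sequence 8 steps (steps 1, 2, 4, 5, 6, 7, 8, 9).

**Steps most likely to fail**

1. Step 9. Methanol may capture the oxocarbenium ion with poor facial selectivity, or the ion may lose a proton from C5 and aromatise. The fallback installs the mixed ketal before the ring exists and gives up the convergence. It sets out from 9: AgOTf, 2,6-lutidine and methanol convert the acyclic O,S-acetal into methyl (E)-4-(2-allyl-4,5-dimethoxyphenoxy)-3,4-dimethoxybut-2-enoate F1. Its γ-anion (LDA, −78 °C) is annulated with allyl acrylate as in step 5 to allyl 5-(2-allyl-4,5-dimethoxyphenoxy)-4,5-dimethoxy-2-oxocyclohex-3-ene-1-carboxylate F2. Pd/formate deallylation–decarboxylation gives 4-(2-allyl-4,5-dimethoxyphenoxy)-3,4-dimethoxycyclohex-2-en-1-one F3, and NaHMDS/allyl chloroformate gives allyl 4-(2-allyl-4,5-dimethoxyphenoxy)-4,5-dimethoxycyclohexa-1,5-dien-1-yl carbonate F4. The asymmetric decarboxylative allylation of racemic F4 should then give the target together with its C4 epimer (4S,6S)-6-allyl-4-(2-allyl-4,5-dimethoxyphenoxy)-3,4-dimethoxycyclohex-2-en-1-one F5, which is removed by chromatography. The fallback comes back to the route at 19.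

2. Step 5. The dienolate may attack through its α- instead of its γ-terminus, the conjugate addition may revert, or the acrylate may oligomerise before the ring closes. The fallback separates the two bond formations. It sets out from 9: a base-catalysed Michael addition under thermodynamic control (KOt-Bu 10 mol %, t-BuOH–THF, 0 °C, allyl acrylate added slowly) gives the neutral diester 1-allyl 7-methyl (E)-4-(2-allyl-4,5-dimethoxyphenoxy)-5-methoxy-4-(phenylthio)hept-5-enedioate F6, which is isolated. A separate Dieckmann condensation (LiHMDS, THF, −78 to 0 °C), in which C6 is the only enolisable position, closes the C1–C6 bond. The fallback comes back to the route at 12.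

3. Step 8. Enantiofacial control in the allylation of the tertiary enolate may be eroded, because the racemic C4 centre pairs matched and mismatched with the ligand. The fallback sets C6 by enantioselective protonation instead of allylation. It sets out from 12: C-allylation of the β-keto ester (K2CO3, allyl bromide, acetone) gives allyl 1-allyl-5-(2-allyl-4,5-dimethoxyphenoxy)-4-methoxy-2-oxo-5-(phenylthio)cyclohex-3-ene-1-carboxylate F7. Pd-catalysed enantioselective decarboxylative protonation (Pd(OAc)2, the t-Bu-PHOX enantiomer chosen to give the 6S product, HCO2H, 4 Å MS, dioxane, 40 °C) then delivers the C6–H bond. The fallback comes back to the route at 16.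

Further compounds
F1 | step 9 | methyl (E)-4-(2-allyl-4,5-dimethoxyphenoxy)-3,4-dimethoxybut-2-enoate (racemic) | COC(=O)/C=C(/OC)C(OC)Oc1cc(OC)c(OC)cc1CC=C
F2 | step 9 | allyl 5-(2-allyl-4,5-dimethoxyphenoxy)-4,5-dimethoxy-2-oxocyclohex-3-ene-1-carboxylate (mixture of stereoisomers) | C=CCOC(=O)C1CC(OC)(Oc2cc(OC)c(OC)cc2CC=C)C(OC)=CC1=O
F3 | step 9 | 4-(2-allyl-4,5-dimethoxyphenoxy)-3,4-dimethoxycyclohex-2-en-1-one (racemic) | C=CCc1cc(OC)c(OC)cc1OC1(OC)CCC(=O)C=C1OC
F4 | step 9 | allyl 4-(2-allyl-4,5-dimethoxyphenoxy)-4,5-dimethoxycyclohexa-1,5-dien-1-yl carbonate (racemic) | C=CCOC(=O)OC1=CCC(OC)(Oc2cc(OC)c(OC)cc2CC=C)C(OC)=C1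
F5 | step 9 | (4S,6S)-6-allyl-4-(2-allyl-4,5-dimethoxyphenoxy)-3,4-dimethoxycyclohex-2-en-1-one | C=CCc1cc(OC)c(OC)cc1O[C@@]1(OC)C[C@H](CC=C)C(=O)C=C1OC
F6 | step 5 | 1-allyl 7-methyl (E)-4-(2-allyl-4,5-dimethoxyphenoxy)-5-methoxy-4-(phenylthio)hept-5-enedioate (racemic) | COC(=O)/C=C(/OC)C(Oc1cc(OC)c(OC)cc1CC=C)(Sc1ccccc1)CCC(=O)OCC=C
F7 | step 8 | allyl 1-allyl-5-(2-allyl-4,5-dimethoxyphenoxy)-4-methoxy-2-oxo-5-(phenylthio)cyclohex-3-ene-1-carboxylate (mixture of stereoisomers) | C=CCOC(=O)C1(CC=C)CC(Oc2cc(OC)c(OC)cc2CC=C)(Sc2ccccc2)C(OC)=CC1=O
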